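Late in Tuesday's, Wednesday's and Thursday's flasks the ring in hand is a running total: the activated form standing in the flask turns to ring at 0.010 min⁻¹, minute after minute.

    starting material + activator → activated form (k1 = 1.5 L mol⁻¹ min⁻¹)
    activated form → ring (k2 = 0.010 min⁻¹)
    starting material + activated form → open dimer (k3 = 0.17 L mol⁻¹ min⁻¹)
    capture agent + activated form → trapped intermediate (k4 = 0.0080 L mol⁻¹ min⁻¹)
    activator → decomposed reagent (k5 = 0.025 min⁻¹)

| flask | starting material | activator | capture agent | time | remark |
|---|---|---|---|---|---|
| Tuesday's | 0.14 M | 0.950 equiv | 2.80 mM | 50 min | everything together in a closed stirred flask, run for 50 min |
| Wednesday's | 0.14 M (fed, over 25.0 min) | 0.950 equiv | 2.80 mM | 50 min | all but starting material at the start; starting material goes in evenly over 25.0 min, the run ends at 50 min |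
| Sunday's | 0.14 M | 0.950 equiv | 2.80 mM |  | one stirred flow tank at steady state, fed with the mixture as stated, mean residence time 50 min |
| Thursday's | 0.14 M | 0.950 equiv (fed, over 25.0 min) | 2.80 mM | 50 min | a stirred flask in which activator is dosed at a steady rate over 25.0 min without added volume, worked up at 50 min |

- in percentages every species weighs as the starting material in it: one open dimer counts as two
- the stated concentrations are those of everything mixed, before any reaction; amounts are the same in each set-up
- the feed brings no volume worth counting
- run time (Tuesday's): 50 min

- the set-up with the highest amount of ring at the outlet or at the end, in percent of the starting material put in ("none" if the first two lie within 2 percentage points) (Tuesday's / Wednesday's / Sunday's / Thursday's / none)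
- amount of ring at the outlet or at the end, in percent of the starting material put in, Tuesday's
- amount of ring at the outlet or at the end, in percent of the starting material put in, Wednesday's
- amount of ring at the outlet or at the end, in percent of the starting material put in, Sunday's
- amount of ring at the outlet or at the end, in percent of the starting material put in, Thursday's

The fastest rung of the ladder is activation. With Tuesday's charges as mixed, starting material halves by step 1 in 3.5 min, sooner than the activator halves by its own decomposition, in 28 min. So in Tuesday's flask the activator goes mostly to activated form, and the reckoning here starts that form at 0.849 of the charge. On the next rung activated form drains to open dimer, with a half-life of 29 min as charged, and more slowly to ring, in 69 min. The last rung, capture, takes 520 h, far longer, so the capture agent drops out of the reckoning.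

Ring at the end is the mean fraction of activated form times the ring clock, the rate constant of step 2 multiplied by the run time, 0.500. Replacing the curve by its mean, a decay from the starting level at the charged drain of 0.0338 min⁻¹ averages 0.410 over Tuesday's run, which gives 20.5% ring. In Thursday's flask, dosing the activator over 25.0 min turns the opening of the curve into a ramp, and a ramp has the mean of its ends, so the reckoned mean shrinks by a factor 0.750, and Thursday's is reckoned at 15.4%. In Wednesday's flask the starting material comes in over the same 25.0 min, so the same factor is taken, and the activator waits 12.5 min on average and keeps 0.732 of itself against its decomposition, which gives a reckoned 11.3%. In Sunday's tank the outlet level stands in for the mean and the mean residence time, 50 min, for the run time, so ring is the clock times that level, and this reckoning stops there.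

The forecast says Tuesday's, with 22.2%, 14.9%, 15.1% and 16.8% in the order asked. Its figures for Tuesday's, Wednesday's and Thursday's flasks each stand above the reckoning here. Its ground for Wednesday's is: “slow substrate feed lets the activator decompose while it waits”.

The simulation gives 22.8%, 14.8%, 15.1% and 16.8%, so Tuesday's leads, and the forecast held.

Divided by the clock, Tuesday's ring reads as a mean activated form of 0.456, against the 0.410 reckoned. Thursday's flask, read later, takes the same step. At 50.0 min it holds 16.8% ring and 41.9% activated form, and at 2.0 h it holds 18.8% activated form, so the mean of those ends is 30.3%. The clock for the added 70.0 min is 0.700, which brings the reckoned ring to 38.0%. Thursday's flask read at 2.0 h holds 37.1% ring.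

(Its constants are invented; the result is computed.)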